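**Plan**

1. Retrosynthesis (prostanoid numbering: C1 ester carbon, C8–C12 ring, C13–C20 octenyl chain): the C5=C6 olefin is cut first (Wittig reaction on a C6 lactol). The ring bonds C9–C10 and C8–C12 are then cut together, leaving dichlorovinyl ketone 7 (C10–C20) and axially chiral 1-ethoxyallene 14 (C6–C9).
2. Enabling feature: in the cyclopentenone ring the C9 carbonyl with the exocyclic C8=C7 olefin is a masked 1-alkoxyallene (C9 acyl-anion carbon, C8 nucleophilic enol-ether carbon). The C12 carbinol with the C11=C10–Cl unit is a masked β,β-dichlorovinyl ketone (C10 vinylogous acid chloride, C12 ketone).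
3. Forward: 7 (steps 1–4) and 14 (steps 5–6) are joined in step 7, which closes the only ring with chlorine, tertiary carbinol and exocyclic olefin in place. Step 8 oxidizes C6 and funnels the exocyclic olefin to 7E through a lactol; step 10 appends C1–C5.
4. Stereochemistry: 12R by axis-to-centre transfer from the aS allene, whose axis comes from a 2R propargylic carbinol made by catalytic asymmetric alkynylation. 14Z is bought with 1; 7E arises by equilibration into the lactol; 5Z by a salt-free Wittig reaction.

Key step: step 7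

Assumption: in the cyclization the protonated C12 oxygen takes the inside position of the U-shaped cation and the CH2OSi group of the allene turns away from C12; on this basis aS-14 leads to 12R, and the antipodal ligand would be used in step 5 should the sense prove opposite.

**Route**

Step 1
Reactants: 1 (3Z)-non-3-en-1-ol
Product: 2 (3Z)-non-3-enal
Conditions: DMP, CH2Cl2, 0 °C; used crude
Reagents that add atoms: none
Why: Dess–Martin oxidation of the primary alcohol is neutral and fast, so the β,γ-unsaturated aldehyde should form without migration or isomerization of the 14Z olefin that comes with 1; no stereocenter is formed.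

Step 2
Reactants: 2 (3Z)-non-3-enal; 3 (Z)-1,2-dichloroethene
Product: 5 (5Z)-1-chloroundec-5-en-1-yn-3-ol (racemic), via lithium chloroacetylide 4 (not isolated)
Conditions: 3, MeLi (2 equiv), Et2O, 0 °C; then 2, −78 °C; then H2O
Reagents that add atoms: none
Why: Twofold dehydrochlorination–metalation of 3 gives the lithium acetylide, whose 1,2-addition to the aldehyde at −78 °C (acetylide addition) should outrun enolization; the carbinol centre forms racemic and is removed in step 3.

Step 3
Reactants: 5 (5Z)-1-chloroundec-5-en-1-yn-3-ol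
Product: 6 (5Z)-1-chloroundec-5-en-1-yn-3-one
Conditions: DMP, CH2Cl2, 0 °C
Reagents that add atoms: none
Why: Dess–Martin oxidation of the propargylic alcohol gives the ynone under non-basic conditions, so the skipped olefin should not be drawn into conjugation; the racemic centre is erased.

Step 4
Reactants: 6 (5Z)-1-chloroundec-5-en-1-yn-3-one
Product: 7 (5Z)-1,1-dichloroundeca-1,5-dien-3-one
Conditions: LiCl, AcOH, 23 °C
Reagents that add atoms: lithium chloride [Li+].[Cl-]
Why: Conjugate hydrochlorination of an ynone (chloride to the β-carbon, proton to the α-carbon) should turn the chloroalkynone into the β,β-dichlorovinyl ketone, a vinylogous acid chloride; no stereocenter is formed.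

Step 5
Reactants: 8 2-[(tert-butyldimethylsilyl)oxy]acetaldehyde; 9 ethoxyethyne
Product: 11 (2R)-1-[(tert-butyldimethylsilyl)oxy]-4-ethoxybut-3-yn-2-ol, via (ethoxyethynyl)methylzinc 10 (not isolated)
Conditions: 9, Me2Zn, ProPhenol ligand (20 mol %, the antipode that directs Re-face attack), Ph3PO (40 mol %), toluene, 0 °C; then 8; then H2O
Reagents that add atoms: none
Why: Catalytic enantioselective alkynylation of the aldehyde by the zinc acetylide held in the dinuclear zinc–ProPhenol pocket; attack on the Re face of 8 sets the 2R carbinol, which is the source of all later chirality.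

Step 6
Reactants: 11 (2R)-1-[(tert-butyldimethylsilyl)oxy]-4-ethoxybut-3-yn-2-ol
Product: 14 (aS)-tert-butyl[(4-ethoxybuta-2,3-dien-1-yl)oxy]dimethylsilane, via sulfonylhydrazine adduct 12 (not isolated), via propargylic diazene 13 (not isolated)
Conditions: PPh3, DEAD, THF, −15 °C; then NBSH (2-nitrobenzenesulfonyl hydrazide), −15 → 23 °C
Reagents that add atoms: none
Why: Myers allene synthesis, in which Mitsunobu displacement by the hydrazide with inversion, loss of arenesulfinic acid and suprafacial retro-ene loss of N2 from the diazene place hydrogen anti to the original C–O bond, so that the 2R centre should be converted into the aS axis.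

Step 7
Reactants: 14 (aS)-tert-butyl[(4-ethoxybuta-2,3-dien-1-yl)oxy]dimethylsilane; 7 (5Z)-1,1-dichloroundeca-1,5-dien-3-one
Product: 19 (4R,5Z)-2-chloro-4-hydroxy-5-(2-hydroxyethylidene)-4-[(2Z)-oct-2-en-1-yl]cyclopent-2-en-1-one, via lithioallene 15 (not isolated), via allenylstannane 16 (not isolated), via chlorotrienone 17 (not isolated), via silyl ether 18 (not isolated)
Conditions: 14, n-BuLi, THF, −78 °C; Bu3SnCl, −78 → 0 °C; 7, Pd2(dba)3 (2.5 mol %), AsPh3 (10 mol %), 23 °C; volatiles exchanged for CH2Cl2 in the same flask; TfOH (3 equiv), −78 → −40 °C; then 1 M aq. HCl–THF, 23 °C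
Reagents that add atoms: water O
Why: Proposed new method: Lithiation of 14 at the oxygen-bearing allene carbon and stannylation give 16, whose Stille coupling with the C–Cl bond of 7 that lies trans to the acyl group forges C9–C10 and should give chlorotrienone 17; TfOH then O-protonates the ketone to a 1-hydroxy-4-ethoxypentadienyl cation (C12–C11–C10–C9–C8) that, after rotation about the weakened C10–C11 bond, closes C8–C12 by 4π conrotation, and water hydrolyses the resulting C9 ethoxy-oxocarbenium ion to the ketone and removes the silyl group. The closest known reaction types are the cationic cyclopentannelation of lithiated 1-alkoxyallenes (allene ether Nazarov cyclization, including axis-to-centre chirality transfer), the Piancatelli 4π closure of 1-hydroxy-4-oxypentadienyl cations and the trans-selective mono-coupling of 1,1-dihaloalkenes; new here are the entry by vinylic substitution on a β,β-dichlorovinyl ketone, which leaves chlorine on C10, and a ketone carbon as the cationic terminus. The one ring, the cyclopentenone, is closed by this 4π-conrotatory electrocyclization, formally a 5-(enolendo)-exo-trig attack of the allenyl enol-ether carbon C8 on the activated C12 ketone, driven by release of allene strain and by formation of the oxygen-stabilized C9 cation. C12 is controlled by the aS allene axis: the CH2OSi group on C7 turns away from the approaching C12 terminus, which fixes the sense of conrotation, and with the small protonated oxygen inside the U-shaped cation this sense should place OH and octenyl as in 12R, the exocyclic olefin emerging 7Z (corrected in step 8). The step needs C-closure to beat O-closure (oxa-6π to an alkylidene-pyran), which the trans-selective coupling secures because the cis geometry is reached only in the O-protonated cation whose oxygen is no longer nucleophilic, and it needs site-selective coupling, secured by the better accessibility of the chlorine trans to the acyl group.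

Step 8
Reactants: 19 (4R,5Z)-2-chloro-4-hydroxy-5-(2-hydroxyethylidene)-4-[(2Z)-oct-2-en-1-yl]cyclopent-2-en-1-one
Product: 21 (6aR)-5-chloro-2-hydroxy-6a-[(2Z)-oct-2-en-1-yl]-2,6a-dihydro-4H-cyclopenta[b]furan-4-one, via (7Z)-oxo-enal 20 (not isolated)
Conditions: DMP (1.0 equiv), CH2Cl2, 0 °C; then pyridine, 23 °C
Reagents that add atoms: none
Why: Dess–Martin oxidation should take only the primary allylic alcohol and, once the oxidant is spent, pyridine isomerizes the 4-oxo-enal by reversible conjugate addition to the trans-enedicarbonyl (7E) form, which alone can close onto the C12 hydroxyl as lactol 21, so every exocyclic isomer funnels into 7E; the hemiacetal carbon is an inconsequential anomeric mixture.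

Step 9
Reactants: 22 methyl 5-bromopentanoate
Product: 23 (5-methoxy-5-oxopentyl)triphenylphosphonium bromide
Conditions: PPh3, MeCN, reflux
Reagents that add atoms: triphenylphosphine c1ccc(cc1)P(c1ccccc1)c1ccccc1
Why: SN2 quaternization of triphenylphosphine by a primary bromide should give the Wittig salt cleanly; no stereocenter is formed.

Step 10
Reactants: 21 (6aR)-5-chloro-2-hydroxy-6a-[(2Z)-oct-2-en-1-yl]-2,6a-dihydro-4H-cyclopenta[b]furan-4-one; 23 (5-methoxy-5-oxopentyl)triphenylphosphonium bromide
Product: 25 methyl (5Z,7E,12R,14Z)-10-chloro-12-hydroxy-9-oxoprosta-5,7,10,14-tetraen-1-oate, via phosphorus ylide 24 (not isolated)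
Conditions: 23 (2.5 equiv), NaN(SiMe3)2 (2.4 equiv), THF, −78 °C; then 21, −78 → −20 °C; then pH 7 buffer
Reagents that add atoms: none
Why: Wittig olefination of the ring-opened hydroxy-enal form of the lactol with a salt-free non-stabilized ylide (the lactol olefination used for prostaglandin α-chains) should be kinetically Z-selective through the cis-oxaphosphetane and set 5Z while the 7E olefin, fixed in the lactol ring, is untouched; the first equivalent of ylide serves as the base that opens the lactol.

**Compound list**

1 | (3Z)-non-3-en-1-ol | CCCCC/C=C\CCO | starting material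
2 | (3Z)-non-3-enal | CCCCC/C=C\CC=O | intermediate
3 | (Z)-1,2-dichloroethene | Cl/C=C\Cl | starting material
4 | lithium chloroacetylide | [Li]C#CCl | intermediate (not isolated)
5 | (5Z)-1-chloroundec-5-en-1-yn-3-ol (racemic) | CCCCC/C=C\CC(O)C#CCl | intermediate
6 | (5Z)-1-chloroundec-5-en-1-yn-3-one | CCCCC/C=C\CC(=O)C#CCl | intermediate
7 | (5Z)-1,1-dichloroundeca-1,5-dien-3-one | CCCCC/C=C\CC(=O)C=C(Cl)Cl | intermediate
8 | 2-[(tert-butyldimethylsilyl)oxy]acetaldehyde | O=CCO[Si](C)(C)C(C)(C)C | starting material
9 | ethoxyethyne (ethoxyacetylene) | CCOC#C | starting material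
10 | (ethoxyethynyl)methylzinc | CCOC#C[Zn]C | intermediate (not isolated)
11 | (2R)-1-[(tert-butyldimethylsilyl)oxy]-4-ethoxybut-3-yn-2-ol | CCOC#C[C@@H](O)CO[Si](C)(C)C(C)(C)C | intermediate
12 | N-{(2S)-1-[(tert-butyldimethylsilyl)oxy]-4-ethoxybut-3-yn-2-yl}-2-nitrobenzenesulfonohydrazide (alkylated on the sulfonylated nitrogen) | CCOC#C[C@H](N(N)S(=O)(=O)c1ccccc1[N+](=O)[O-])CO[Si](C)(C)C(C)(C)C | intermediate (not isolated)
13 | {(2S)-1-[(tert-butyldimethylsilyl)oxy]-4-ethoxybut-3-yn-2-yl}diazene | CCOC#C[C@H](N=N)CO[Si](C)(C)C(C)(C)C | intermediate (not isolated)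
14 | (aS)-tert-butyl[(4-ethoxybuta-2,3-dien-1-yl)oxy]dimethylsilane | CCOC=[C@@]=CCO[Si](C)(C)C(C)(C)C | intermediate
15 | (aS)-{4-[(tert-butyldimethylsilyl)oxy]-1-ethoxybuta-1,2-dien-1-yl}lithium | CCOC([Li])=[C@@]=CCO[Si](C)(C)C(C)(C)C | intermediate (not isolated)
16 | tributyl{4-[(tert-butyldimethylsilyl)oxy]-1-ethoxybuta-1,2-dien-1-yl}stannane, axis as in 14 (formally aR because tin outranks oxygen) | CCOC([Sn](CCCC)(CCCC)CCCC)=[C@@]=CCO[Si](C)(C)C(C)(C)C | intermediate (not isolated)
17 | (aS,5Z,9Z)-1-[(tert-butyldimethylsilyl)oxy]-5-chloro-4-ethoxypentadeca-2,3,5,9-tetraen-7-one | CCOC(/C(Cl)=C/C(=O)C/C=C\CCCCC)=[C@@]=CCO[Si](C)(C)C(C)(C)C | intermediate (not isolated)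
18 | (4R,5Z)-5-{2-[(tert-butyldimethylsilyl)oxy]ethylidene}-2-chloro-4-hydroxy-4-[(2Z)-oct-2-en-1-yl]cyclopent-2-en-1-one | CCCCC/C=C\C[C@@]1(O)C=C(Cl)C(=O)/C1=C\CO[Si](C)(C)C(C)(C)C | intermediate (not isolated)
19 | (4R,5Z)-2-chloro-4-hydroxy-5-(2-hydroxyethylidene)-4-[(2Z)-oct-2-en-1-yl]cyclopent-2-en-1-one | CCCCC/C=C\C[C@@]1(O)C=C(Cl)C(=O)/C1=C\CO | intermediate
20 | (2Z)-2-{(5R)-3-chloro-5-hydroxy-5-[(2Z)-oct-2-en-1-yl]-2-oxocyclopent-3-en-1-ylidene}acetaldehyde | CCCCC/C=C\C[C@@]1(O)C=C(Cl)C(=O)/C1=C\C=O | intermediate (not isolated)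
21 | (6aR)-5-chloro-2-hydroxy-6a-[(2Z)-oct-2-en-1-yl]-2,6a-dihydro-4H-cyclopenta[b]furan-4-one (anomer mixture at C2, in equilibrium with its open 7E hydroxy-enal) | CCCCC/C=C\C[C@@]12C=C(Cl)C(=O)C1=CC(O)O2 | intermediate
22 | methyl 5-bromopentanoate | COC(=O)CCCCBr | starting material
23 | (5-methoxy-5-oxopentyl)triphenylphosphonium bromide | COC(=O)CCCC[P+](c1ccccc1)(c1ccccc1)c1ccccc1.[Br-] | intermediate
24 | methyl 5-(triphenyl-λ5-phosphanylidene)pentanoate | COC(=O)CCCC=P(c1ccccc1)(c1ccccc1)c1ccccc1 | intermediate (not isolated)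
25 | methyl (5Z,7E,12R,14Z)-10-chloro-12-hydroxy-9-oxoprosta-5,7,10,14-tetraen-1-oate (chlorovulone I) | CCCCC/C=C\C[C@@]1(O)C=C(Cl)C(=O)/C1=C/C=C\CCCC(=O)OC | target

**Step count and risks**

Total steps: 10. Longest linear sequence: 7 steps (1, 2, 3, 4, 7, 8, 10).

Most likely to fail, in order:

1. Step 7. Three processes threaten it:
   - loss of trans-selectivity in the coupling would give a cis-chlorotrienone that closes through oxygen (oxa-6π) to an alkylidene-pyran;
   - the acid may protonate the allenyl ether on carbon instead of the ketone on oxygen;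
   - propargyl–allenyl scrambling at tin or palladium, or a cyclization with the CH2 group inside, would erode the transfer of chirality.

   The fallback makes the same two ring bonds by the established amide version of the allene ether Nazarov cyclopentannelation and introduces chlorine afterwards. It sets out from aldehyde 2 and allene 14 (as lithioallene 15) and returns to the route at diol 19. Aldehyde 2 is homologated with 2-diazo-1-(morpholin-4-yl)ethanone and catalytic SnCl2 (Roskamp reaction) to (5Z)-1-(morpholin-4-yl)undec-5-ene-1,3-dione F1. O-alkylation (NaH, MOMCl) gives the enol ether enamide (2Z,5Z)-3-(methoxymethoxy)-1-(morpholin-4-yl)undeca-2,5-dien-1-one F2. Addition of 15 to the amide carbonyl of F2 at −78 °C and a mild acidic quench (aq. KH2PO4) trigger Nazarov closure to the diosphenol (4R,5Z)-5-{2-[(tert-butyldimethylsilyl)oxy]ethylidene}-2-hydroxy-4-(methoxymethoxy)-4-[(2Z)-oct-2-en-1-yl]cyclopent-2-en-1-one F3. The enol is converted with PhNTf2 and Et3N into the enol triflate F4, and palladium-catalysed halide exchange (Pd2(dba)3, t-BuBrettPhos, KCl) gives the protected chloro-enone F5. Aqueous HCl–THF then removes the methoxymethyl and silyl groups to give 19.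

2. Step 10. The basic ylide may add in conjugate fashion to the chlorodienone, or the lactolate may open too slowly at low temperature, so that the olefination is outrun by decomposition.

   The fallback builds the 5Z olefin without a carbon base; it sets out from lactol 21 and returns at target 25. Ramirez olefination (CBr4, PPh3, Zn) of the open aldehyde form gives (4R,5E)-2-chloro-5-(3,3-dibromoprop-2-en-1-ylidene)-4-hydroxy-4-[(2Z)-oct-2-en-1-yl]cyclopent-2-en-1-one F6. Palladium-catalysed hydrogenolysis of the bromine trans to the ring (Bu3SnH, Pd(PPh3)4) gives the (Z)-bromodiene (4R,5E)-5-[(2Z)-3-bromoprop-2-en-1-ylidene]-2-chloro-4-hydroxy-4-[(2Z)-oct-2-en-1-yl]cyclopent-2-en-1-one F7. Negishi coupling of F7 with (4-methoxy-4-oxobutyl)zinc bromide (Pd2(dba)3, tri(2-furyl)phosphine) proceeds with retention and gives 25.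

3. Step 6. The ynol-ether carbinol may rearrange (Meyer–Schuster type) under the acidic by-products of the Mitsunobu step, or the diazene may lose nitrogen without full transfer of chirality to the axis.

   The fallback forms the allene by anti-selective SN2′ hydride delivery; it sets out from carbinol 11 and returns at allene 14. Acylation (ClCO2Me, pyridine) gives (2R)-1-[(tert-butyldimethylsilyl)oxy]-4-ethoxybut-3-yn-2-yl methyl carbonate F8. Copper hydride reduction ((IPr)CuCl with IPr = 1,3-bis(2,6-diisopropylphenyl)imidazol-2-ylidene, NaOt-Bu, polymethylhydrosiloxane) delivers hydride anti to the carbonate and gives the same aS allene 14.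

**Further compounds**

F1 | step 7 | (5Z)-1-(morpholin-4-yl)undec-5-ene-1,3-dione | CCCCC/C=C\CC(=O)CC(=O)N1CCOCC1
F2 | step 7 | (2Z,5Z)-3-(methoxymethoxy)-1-(morpholin-4-yl)undeca-2,5-dien-1-one | CCCCC/C=C\C/C(OCOC)=C/C(=O)N1CCOCC1
F3 | step 7 | (4R,5Z)-5-{2-[(tert-butyldimethylsilyl)oxy]ethylidene}-2-hydroxy-4-(methoxymethoxy)-4-[(2Z)-oct-2-en-1-yl]cyclopent-2-en-1-one | CCCCC/C=C\C[C@@]1(OCOC)C=C(O)C(=O)/C1=C\CO[Si](C)(C)C(C)(C)C
F4 | step 7 | (4R,5Z)-5-{2-[(tert-butyldimethylsilyl)oxy]ethylidene}-4-(methoxymethoxy)-4-[(2Z)-oct-2-en-1-yl]-1-oxocyclopent-2-en-2-yl trifluoromethanesulfonate | CCCCC/C=C\C[C@@]1(OCOC)C=C(OS(=O)(=O)C(F)(F)F)C(=O)/C1=C\CO[Si](C)(C)C(C)(C)C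
F5 | step 7 | (4R,5Z)-5-{2-[(tert-butyldimethylsilyl)oxy]ethylidene}-2-chloro-4-(methoxymethoxy)-4-[(2Z)-oct-2-en-1-yl]cyclopent-2-en-1-one | CCCCC/C=C\C[C@@]1(OCOC)C=C(Cl)C(=O)/C1=C\CO[Si](C)(C)C(C)(C)C
F6 | step 10 | (4R,5E)-2-chloro-5-(3,3-dibromoprop-2-en-1-ylidene)-4-hydroxy-4-[(2Z)-oct-2-en-1-yl]cyclopent-2-en-1-one | CCCCC/C=C\C[C@@]1(O)C=C(Cl)C(=O)/C1=C/C=C(Br)Br
F7 | step 10 | (4R,5E)-5-[(2Z)-3-bromoprop-2-en-1-ylidene]-2-chloro-4-hydroxy-4-[(2Z)-oct-2-en-1-yl]cyclopent-2-en-1-one | CCCCC/C=C\C[C@@]1(O)C=C(Cl)C(=O)/C1=C/C=C\Br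
F8 | step 6 | (2R)-1-[(tert-butyldimethylsilyl)oxy]-4-ethoxybut-3-yn-2-yl methyl carbonate | CCOC#C[C@@H](OC(=O)OC)CO[Si](C)(C)C(C)(C)C
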